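**Retrosynthetic overview**
1. The target comes from its 5,7-di-O-benzyl ether by hydrogenolysis as the last step, with no change to the skeleton.
2. The pyran ring is the only ring made and is closed after all C–C bonds are in place. The O1–C2 bond forms by Markovnikov alkoxymercuration of an (R)-1-aryl-3-methylbut-3-enyl silyl ether, using the phenol that lies between the two carbon side chains.
3. The key bond is C3–C4, and it sets C4 as R. The aryl aldehyde carbon becomes a chiral α-silyloxybenzyl-copper nucleophile and couples with the π-methallyl-palladium electrophile released from the neighbouring aryl methallyl ether.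
4. The aldehyde comes from chelation-controlled O-differentiation (outer OH benzyl, central OH methallyl), preceded by Rieche formylation and Friedel–Crafts acylation of 2-methylphloroglucinol with 3-phenylpropanoic acid.

Assumption: which antipode of the C2-symmetric carbene ligand gives the R carbinol on this substrate must be found by experiment (Mosher ester of the free carbinol). That antipode of the salt is meant in step 4.

**Step 1**
Reactants: 1 2-methylbenzene-1,3,5-triol; 2 3-phenylpropanoic acid
Product: 3 1-(2,4,6-trihydroxy-3-methylphenyl)-3-phenylpropan-1-one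
Conditions: BF3·OEt2 (solvent), 85 °C, 2 h; aq NaOAc
Reagents that add atoms: none
Why: Friedel–Crafts acylation; the two free ring carbons of 1 are equivalent by symmetry and the first acyl group deactivates the ring, so a single mono-ketone forms.

**Step 2**
Reactants: 3 1-(2,4,6-trihydroxy-3-methylphenyl)-3-phenylpropan-1-one
Product: 5 2,4,6-trihydroxy-3-methyl-5-(3-phenylpropanoyl)benzaldehyde, via alpha-chloro methyl ether 4 (not isolated)
Conditions: Cl2CHOMe (1.2 equiv), TiCl4 (4 equiv), CH2Cl2, −10 to 0 °C; then 1 M aq HCl, rt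
Reagents that add atoms: dichloromethyl methyl ether COC(Cl)Cl; water O
Why: Rieche formylation; the only unsubstituted ring carbon attacks the TiCl4-activated dichloromethyl methyl ether, aqueous acid hydrolyses 4 to the aldehyde, and the enolisable ketone is untouched (a Vilsmeier reagent could close it to a 3-benzylchromone).

**Step 3**
Reactants: 5 2,4,6-trihydroxy-3-methyl-5-(3-phenylpropanoyl)benzaldehyde; 6 3-chloro-2-methylprop-1-ene (methallyl chloride)
Product: 8 2,4-bis(benzyloxy)-3-methyl-6-[(2-methylprop-2-en-1-yl)oxy]-5-(3-phenylpropanoyl)benzaldehyde, via central-phenol dibenzyl ether 7 (not isolated)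
Conditions: BnBr (2.05 equiv), K2CO3 (4 equiv), DMF, 0 °C to rt, 8 h; then 6 (2 equiv), 65 °C, 12 h
Reagents that add atoms: benzyl bromide BrCc1ccccc1
Why: Williamson etherification under chelation control; the hydroxyl between the two carbonyl groups is held in a double hydrogen bond and is the most hindered, so BnBr takes the two outer phenols at room temperature and 6 alkylates the central phenol only on heating in the same flask.

**Step 4 (key step)**
Reactants: 8 2,4-bis(benzyloxy)-3-methyl-6-[(2-methylprop-2-en-1-yl)oxy]-5-(3-phenylpropanoyl)benzaldehyde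
Product: 10 1-{2,4-bis(benzyloxy)-5-[(1R)-1-{[dimethyl(phenyl)silyl]oxy}-3-methylbut-3-en-1-yl]-6-hydroxy-3-methylphenyl}-3-phenylpropan-1-one, via aryl pinacol borate 9 (not isolated)
Conditions: PhMe2Si–Bpin (1.3 equiv), CuCl (10 mol %), trans-1,3-bis(2-isopropylphenyl)-4,5-diphenylimidazolinium tetrafluoroborate (12 mol %) of the handedness required for 10, KOtBu (25 mol %), Pd(dba)2 (5 mol %), 1,1'-bis(diphenylphosphino)ferrocene (6 mol %), toluene, 30 °C; pH 7 buffer
Reagents that add atoms: (dimethylphenylsilyl)boronic acid pinacol ester C[Si](C)(c1ccccc1)B1OC(C)(C)C(C)(C)O1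
Why: Proposed new method: the chiral carbene–Cu–SiMe2Ph species adds to one face of the aldehyde and a [1,2]-Brook shift turns the copper alkoxide into a configurationally stable α-silyloxybenzyl-copper, so the former carbonyl carbon now acts as a carbanion; zerovalent palladium ionises the neighbouring aryl methallyl ether, whose aryloxide is a good leaving group because two carbonyl groups flank it, to a π-methallyl-palladium electrophile; stereospecific Cu-to-Pd transmetalation and reductive elimination join two carbons that are both normally electrophilic, form C3–C4 and fix C4 as R; the released aryloxide takes up Bpin and turns the copper over; the flanked alkoxy groups are twisted out of conjugation, the C–Cu bond is covalent and the irreversible coupling drains the Brook equilibrium, which offsets the electron-rich ring; all O-substituents next to the aldehyde are alkyl groups, so nothing can migrate to the copper alkoxide; the closest known reaction type is the synergistic copper/palladium reductive three-component coupling of aromatic aldehydes, silylboronates and allylic carbonates, from which this differs only in using an internal aryl ether as allyl donor, so methallyl exchange between molecules is degenerate and every methallyl group ends on carbon.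

**Step 5**
Reactants: 10 1-{2,4-bis(benzyloxy)-5-[(1R)-1-{[dimethyl(phenyl)silyl]oxy}-3-methylbut-3-en-1-yl]-6-hydroxy-3-methylphenyl}-3-phenylpropan-1-one
Product: 13 1-[(4R)-5,7-bis(benzyloxy)-4-hydroxy-2,2,6-trimethylchroman-8-yl]-3-phenylpropan-1-one, via organomercury acetate 11 (not isolated), via chroman silyl ether 12 (not isolated)
Conditions: Hg(OAc)2 (1.05 equiv), THF, 0 °C, 30 min; then NaBH4 (1 equiv), 2 M aq NaOH, 0 °C; then MeOH, rt, 3 h
Reagents that add atoms: none
Why: Intramolecular alkoxymercuration–demercuration; the only free phenol adds in Markovnikov 6-exo fashion to the mercurinium ion of the 1,1-disubstituted alkene without the strong acid that would ionise the silyl-capped benzylic C4–O bond, the benzyl group on the other flanking oxygen rules out the isomeric ring, NaBH4 replaces mercury by hydrogen so that C2 carries two identical methyl groups, and alkaline methanol cleaves the labile silyl ether at silicon, leaving C4 as R and the di-ortho-substituted ketone intact.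

**Step 6**
Reactants: 13 1-[(4R)-5,7-bis(benzyloxy)-4-hydroxy-2,2,6-trimethylchroman-8-yl]-3-phenylpropan-1-one
Product: 14 1-[(4R)-4,5,7-trihydroxy-2,2,6-trimethylchroman-8-yl]-3-phenylpropan-1-one (target)
Conditions: H2 (1 atm), Pd/C (10 wt % Pd on carbon), solid NaHCO3, EtOAc, rt, stopped at 2 equiv uptake
Reagents that add atoms: none
Why: Heterogeneous hydrogenolysis of aryl benzyl ethers; the O-benzyl groups bind to palladium through their own phenyl rings and cleave quickly, while the C4–O bond sits on a hexasubstituted ring that cannot lie flat on the metal and is not ionised in acid-free medium, so the R carbinol and the aryl ketone survive.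

**Compound list**

| No. | Name | SMILES | Role |
|---|---|---|---|
| 1 | 2-methylbenzene-1,3,5-triol | Cc1c(O)cc(O)cc1O | starting material |
| 2 | 3-phenylpropanoic acid | OC(=O)CCc1ccccc1 | starting material |
| 3 | 1-(2,4,6-trihydroxy-3-methylphenyl)-3-phenylpropan-1-one | Cc1c(O)cc(O)c(C(=O)CCc2ccccc2)c1O | intermediate |
| 4 | 1-{3-[chloro(methoxy)methyl]-2,4,6-trihydroxy-5-methylphenyl}-3-phenylpropan-1-one (racemic, not isolated) | Cc1c(O)c(C(Cl)OC)c(O)c(C(=O)CCc2ccccc2)c1O | intermediate |
| 5 | 2,4,6-trihydroxy-3-methyl-5-(3-phenylpropanoyl)benzaldehyde | Cc1c(O)c(C=O)c(O)c(C(=O)CCc2ccccc2)c1O | intermediate |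
| 6 | 3-chloro-2-methylprop-1-ene | CC(=C)CCl | starting material |
| 7 | 2,4-bis(benzyloxy)-6-hydroxy-3-methyl-5-(3-phenylpropanoyl)benzaldehyde (not isolated) | Cc1c(OCc2ccccc2)c(C=O)c(O)c(C(=O)CCc2ccccc2)c1OCc1ccccc1 | intermediate |
| 8 | 2,4-bis(benzyloxy)-3-methyl-6-[(2-methylprop-2-en-1-yl)oxy]-5-(3-phenylpropanoyl)benzaldehyde | Cc1c(OCc2ccccc2)c(C=O)c(OCC(C)=C)c(C(=O)CCc2ccccc2)c1OCc1ccccc1 | intermediate |
| 9 | 1-{2,4-bis(benzyloxy)-5-[(1R)-1-{[dimethyl(phenyl)silyl]oxy}-3-methylbut-3-en-1-yl]-3-methyl-6-[(4,4,5,5-tetramethyl-1,3,2-dioxaborolan-2-yl)oxy]phenyl}-3-phenylpropan-1-one (not isolated) | Cc1c(OCc2ccccc2)c([C@H](O[Si](C)(C)c2ccccc2)CC(C)=C)c(OB2OC(C)(C)C(C)(C)O2)c(C(=O)CCc2ccccc2)c1OCc1ccccc1 | intermediate |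
| 10 | 1-{2,4-bis(benzyloxy)-5-[(1R)-1-{[dimethyl(phenyl)silyl]oxy}-3-methylbut-3-en-1-yl]-6-hydroxy-3-methylphenyl}-3-phenylpropan-1-one | Cc1c(OCc2ccccc2)c([C@H](O[Si](C)(C)c2ccccc2)CC(C)=C)c(O)c(C(=O)CCc2ccccc2)c1OCc1ccccc1 | intermediate |
| 11 | {[(4R)-5,7-bis(benzyloxy)-4-{[dimethyl(phenyl)silyl]oxy}-2,6-dimethyl-8-(3-phenylpropanoyl)chroman-2-yl]methyl}mercury acetate (mixture of C2 epimers, not isolated) | Cc1c(OCc2ccccc2)c(C(=O)CCc2ccccc2)c2c(c1OCc1ccccc1)[C@H](O[Si](C)(C)c1ccccc1)CC(C)(C[Hg]OC(C)=O)O2 | intermediate |
| 12 | 1-[(4R)-5,7-bis(benzyloxy)-4-{[dimethyl(phenyl)silyl]oxy}-2,2,6-trimethylchroman-8-yl]-3-phenylpropan-1-one (not isolated) | Cc1c(OCc2ccccc2)c(C(=O)CCc2ccccc2)c2c(c1OCc1ccccc1)[C@H](O[Si](C)(C)c1ccccc1)CC(C)(C)O2 | intermediate |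
| 13 | 1-[(4R)-5,7-bis(benzyloxy)-4-hydroxy-2,2,6-trimethylchroman-8-yl]-3-phenylpropan-1-one | Cc1c(OCc2ccccc2)c(C(=O)CCc2ccccc2)c2c(c1OCc1ccccc1)[C@H](O)CC(C)(C)O2 | intermediate |
| 14 | 1-[(4R)-4,5,7-trihydroxy-2,2,6-trimethylchroman-8-yl]-3-phenylpropan-1-one | Cc1c(O)c(C(=O)CCc2ccccc2)c2c(c1O)[C@H](O)CC(C)(C)O2 | target |

**Total step count:** 6. **Longest linear sequence:** 6 (1 to 14).

**Steps most likely to fail**

**Step 4.** The aldehyde is di-ortho-substituted and sits on an oxygen-rich ring. Silyl-copper addition, the Brook shift or the enantioselectivity may therefore fall short, and palladium may divert the methallyl group to an allylsilane.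

The fallback sets out from 8 and moves the polarity reversal onto the four-carbon partner. An iridium-catalysed transfer-hydrogenative carbonyl methallylation turns electrophilic 6 into a nucleophilic π-methallyl-iridium species. The conditions are [Ir(cod)Cl]2, (R)-BINAP or its antipode, 4-chloro-3-nitrobenzoic acid, Cs2CO3, 6, iPrOH and THF at 100 °C. This species adds to the aldehyde and gives the O-methallyl homoallylic alcohol F1. PhMe2SiCl and imidazole convert it into the O-methallyl silyl ether F2. Pd(PPh3)4 with morpholine then removes the aryl methallyl group, and the route is rejoined at 10.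

**Step 3.** The order "outer phenols first, central phenol last" rests on hydrogen bonding and sterics, and it may give mixed dibenzyl ethers.

The fallback sets out from 5 and reverses the logic. Exhaustive benzylation (BnBr in excess, K2CO3, DMF, 70 °C) gives the tribenzyl ether F3. One equivalent of MgBr2·OEt2 in toluene–Et2O then cleaves the benzyl ether that can chelate magnesium to two flanking carbonyl groups and is the most compressed. This gives isolated 7, where the route is rejoined before methallylation to 8.

**Step 6.** Once the 5-OH is free, the carbinol is an ortho-hydroxybenzylic alcohol. It could be lost by hydrogenolysis or through a quinone methide.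

The fallback sets out from 12, isolated by stopping step 5 after the NaBH4 stage. The carbinol stays masked during hydrogenolysis (H2, Pd/C, EtOAc), which gives the dihydroxy chroman silyl ether F4. The silyl group is then removed last with Bu4NF buffered with AcOH in THF at 0 °C, and the route is rejoined at 14.

**Further compounds**
F1 | step 4 | 1-{2,4-bis(benzyloxy)-5-[(1R)-1-hydroxy-3-methylbut-3-en-1-yl]-3-methyl-6-[(2-methylprop-2-en-1-yl)oxy]phenyl}-3-phenylpropan-1-one | Cc1c(OCc2ccccc2)c([C@H](O)CC(C)=C)c(OCC(C)=C)c(C(=O)CCc2ccccc2)c1OCc1ccccc1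
F2 | step 4 | 1-{2,4-bis(benzyloxy)-5-[(1R)-1-{[dimethyl(phenyl)silyl]oxy}-3-methylbut-3-en-1-yl]-3-methyl-6-[(2-methylprop-2-en-1-yl)oxy]phenyl}-3-phenylpropan-1-one | Cc1c(OCc2ccccc2)c([C@H](O[Si](C)(C)c2ccccc2)CC(C)=C)c(OCC(C)=C)c(C(=O)CCc2ccccc2)c1OCc1ccccc1
F3 | step 3 | 2,4,6-tris(benzyloxy)-3-methyl-5-(3-phenylpropanoyl)benzaldehyde | Cc1c(OCc2ccccc2)c(C=O)c(OCc2ccccc2)c(C(=O)CCc2ccccc2)c1OCc1ccccc1
F4 | step 6 | 1-[(4R)-4-{[dimethyl(phenyl)silyl]oxy}-5,7-dihydroxy-2,2,6-trimethylchroman-8-yl]-3-phenylpropan-1-one | Cc1c(O)c(C(=O)CCc2ccccc2)c2c(c1O)[C@H](O[Si](C)(C)c1ccccc1)CC(C)(C)O2
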